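The numbers in the tables were computed from invented constants, and the scatter is random.

The vessel was a closed, stirred flask of constant volume at 20 °C, charged with 0.20 M of J and 0.100 M of G and followed up to 120 min. The steps proposed for it were J with G giving L and D, the same step helped by D, and G with L giving E.

| setting | gamma | alpha | flask |
|---|---|---|---|
| J | 0.20 M | 0.20 M | 0.20 M |
| G | 0.10 M | 0.10 M | 0.100 M |
| temperature | 20 °C | 26 °C | 20 °C |
| remark | the very flask that is asked about, followed so far | run made earlier |  |
| time |  |  | 2.5 h |

| run | time / min | L / % | J / % |
|---|---|---|---|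
| gamma | 30.0 | 10.1 | 85.6 |
| gamma | 60.0 | 19.5 | 68.8 |
| gamma | 90.0 | 21.6 | 64.2 |
| gamma | 120 | 20.9 | 64.6 |
| alpha | 30.0 | 14.5 | 76.2 |
| alpha | 60.0 | 20.5 | 65.4 |
| alpha | 90.0 | 20.8 | 64.1 |
| alpha | 120 | 20.1 | 65.0 |

(readings scatter by 0.5 percentage points)

- Thursday's: at 2.5 h add G, 100% of the amount charged, then wait 50 min
- Wednesday's: change nothing and wait 50 min more
- Tuesday's: at 2.5 h raise the temperature by 15 K, then wait 50 min
- Sunday's: at 2.5 h take out 90% of the D then present, then wait 50 min

1. L, in percent of the J first charged, at 2.5 h
2. the option that brings most further L ("none" if no option brings more than 2 percentage points) (Thursday's / Wednesday's / Tuesday's / Sunday's / none)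
3. L present, in percent of the J first charged, after Thursday's
4. L present, in percent of the J first charged, after Sunday's

- what is added takes up no volume worth counting
- steps that have been proposed: G + L -> E; J + G -> L + D; J + G + D -> L + 2 D

Two things about the gamma run, this same flask, did not seem to go together. J fell by 14 percentage points in the first half hour and by 17 points in the second, more, so the loss was quickening; yet from 90.0 min to 120 min J stood still, though 64.6% of it was there. The quickening fits a step helped by what it makes (autocatalysis), and a balance cleared up the stop. Every J lost takes one G and leaves one L, and every E takes one more G and removes one L, so E is J lost minus L. The G spent, S = J lost + E, in percent of the J charged, came at 90.0 min to 50.0%, against a charge B of 50.0% of the J. S as read had reached B within the scatter, which makes G the limiting reagent, and the warmer alpha run gave S = 49.9% at 120 min.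

I therefore took L at 2.5 h from the last two readings, about 21.3%. Wednesday's, Tuesday's and Sunday's add no G, so I expected L to stay there, while Thursday's raises B to 100% and was my choice.

The forecast gave 21%, Thursday's, 33% and 21%, on the ground that “no G remains”.

The flask gave 21.1%, Thursday's with a gain of 11 points, 32.2% after Thursday's and 21.1% after Sunday's.

    G + L → E (k = 0.566 L mol⁻¹ min⁻¹, Ea = 45.0 kJ mol⁻¹)
    J + G → L + D (k = 0.0141 L mol⁻¹ min⁻¹, Ea = 53.0 kJ mol⁻¹)
    J + G + D → L + 2 D (k = 4.92 L² mol⁻² min⁻¹, Ea = 37.0 kJ mol⁻¹)
    (constants at 20 °C)

At 150 min the flask held J 64.5% and L 21.1%, so S stood at 49.9%, close to the 50.0% I had read from the gamma run, with 0.021% of the G left. At 35.7 min the D-helped step in this flask used G 2.2 times as fast as the step to E. In a neighbour flask with 0.25 M of G, B is 125%, which is 75 points above the 50.0% read in the gamma run, so once its G is used up, J lost plus E must come to B. The computed flask held J 21.0%, L 32.9%, E 46.0% and G 0%, which makes S 125%.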